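Alpha and eta are charged alike, with 0.020 M of G and 10 mol% of E, which is 0.00200 M of E. They differ in time, 3.0 h against 0.80 h.

| setting | noon | dusk | alpha | eta |
|---|---|---|---|---|
| G | 0.010 M | 0.015 M | 0.020 M | 0.020 M |
| E | 10 mol% | 10 mol% | 10 mol% | 10 mol% |
| remark | run made earlier | run made earlier |  |  |
| time |  |  | 3.0 h | 0.80 h |

| noon: time / h | noon: D / % | dusk: time / h | dusk: D / % |
|---|---|---|---|
| 0.200 | 0 | 0.500 | 13 |
| 0.667 | 12 | 1.00 | 30 |
| 1.00 | 23 | 1.50 | 50 |
| 1.50 | 35 | 2.00 | 62 |
| 2.50 | 52 | 2.50 | 69 |
| 3.00 | 55 | 3.00 | 74 |

(scatter of a reading: 2 percentage points)

- the average divides the monomer in chains by the number of chains begun, living and dead together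
- the analysis behind the earlier runs scatters by 2 percentage points, standard deviation
- candidate steps: G + L -> J + D; G + J -> D + J; E -> L; D + J -> G + J; 2 L -> Z
- the earlier runs do not show the number of chains; that part of a forecast is a guess

* which of the two ends with the longer chains by the average number of monomer units in a chain (chains begun, living or dead) ("neither" if they lie within 10%) (alpha / eta / neither)
* average number of monomer units in a chain (chains begun, living or dead) at the end, alpha
* average number of monomer units in a chain (chains begun, living or dead) at the end, eta

We build the length up one process at a time. With growth by itself, and each E starting one chain at once, G ends up wholly in chains and alpha's length is 10.0 units.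

Now add the return of G from the chains. Noon leaves 0.00450 M of free G at its last reading and dusk leaves 0.00390 M, so we take dusk's figure, still falling, as a reading from above of the level that stays behind, the equilibrium monomer concentration. Alpha has more E than dusk, so we expect it near that level at its end.

Now add slow starting. Define the floor length as monomer in chains divided by the E charged: the length if each E had begun a chain. For alpha it is 8.05, and the true length is the floor divided by the share of E that has begun chains.

For eta the readings of D at its time, interpolated, are 16.4% in noon and 23.2% in dusk. A straight line through them against the G charged, carried on to eta's charge, gives 30.0%, so our estimate of eta's floor is 3.00. The two lengths draw level if eta's share is 0.373 of alpha's; the readings do not show the shares, so this is a judgement, and we commit to alpha.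

The forecast also says alpha, with 10 units for alpha (from 7.5 to 18) and 5 for eta (from 3.3 to 10), adding “Chains are a guess”.

The flask gives alpha, with 8.84 for alpha and 4.48 for eta.

    G + L → J + D (k = 8.84 M⁻¹ min⁻¹)
    G + J → D + J, rate k2*[J]*[G] (k = 9.24 M⁻¹ min⁻¹)
    E → L (k = 0.0347 min⁻¹)
    D + J → G + J, rate k4*[J] as long as [D] is above zero (k = 0.0221 min⁻¹)
    2 L → Z (k = 32.1 M⁻¹ min⁻¹)

Alpha has not come to rest at 3.0 h. By 30.0 h its G falls from 18.3% to 12.0% of the charge, while J moves from 0.00185 M to 0.00186 M, and the length rises to 9.45. Alpha's floor, reckoned from that G, is 8.80 at that time. Eta, left until 8.00 h, reaches 9.44 with G at 12.0%, level with alpha's length at its later time.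

A neighbour of eta with 0.0080 M of G, the loading of E and the time held, lies on the same line of D at 13.7%, a floor of 1.37, and divided by the share that eta's estimated floor and its length imply, 0.670, this gives 2.04. The neighbour flask gives 2.11, with D at 12.3%.

The readings are calculated with made-up constants; the scatter is artificial.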